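**Plan**
Retrosynthetic cuts: first the depside C(=O)–O bond between the ring A carbonyl and O4 of ring B. Next, in each half, the ketone C–pentyl bond of the 2-oxoheptyl arm. Last, and together, the ring C6–CH2 and ring C1–C(=O) bonds.
Enabling feature: in ring B the carboxyl carbon on C1 and the CH2–C(=O) arm on C6 sit on neighbouring ring carbons, and OMe on C2 flanks C1. A 3-alkoxyaryne leaves exactly this array after slipping into a C–CO bond of a malonate. Ring A repeats the array with OH on C2.
Forward order: both benzene rings come ready-made from 5-bromovanillin and no lasting ring is built. Dakin oxidation and a retro-Brook/triflation sequence give the silyl triflate, and aryne insertion gives the homophthalate. Weinreb amide formation and pentyl Grignard addition then give one keto ester that serves both halves.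
Division and joining: MOM removal gives the ring B phenol. BBr3, benzylation and alkaline opening of a temporary isocoumarin lactone give the ring A acid. Carbodiimide coupling and a single hydrogenolysis finish the route.
Stereochemistry: the target has no stereocentre and no double-bond geometry, so none has to be set.

Key step: step 4

Remark: the 2-(2-oxoheptyl)benzoic acids of this route, the target included, are drawn as open-chain keto acids, although each can equilibrate with its cyclic lactol form.

**Step 1**
Reactants: 1 5-bromovanillin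
Product: 3 2-bromo-6-methoxybenzene-1,4-diol, via aryl formate 2 (not isolated)
Conditions: 30% aq H2O2, 1 M NaOH, N2, 0 → 40 °C; then 2 M HCl
Reagents that add atoms: hydrogen peroxide, OO
Why: Dakin oxidation, in which the para-hydroxyl drives aryl migration from carbon to oxygen in the hydroperoxide adduct and formate 2 is saponified in the same alkaline medium.

**Step 2**
Reactants: 3 2-bromo-6-methoxybenzene-1,4-diol
Product: 8 4-hydroxy-2-methoxy-6-(trimethylsilyl)phenyl trifluoromethanesulfonate, via bis(trimethylsilyl) ether 4 (not isolated), via aryllithium 5 (not isolated), via lithium phenoxide 6 (not isolated), via silyloxy triflate 7 (not isolated)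
Conditions: HMDS, THF, 70 °C, then evaporate; n-BuLi, THF, −100 → −78 °C; Tf2O, −100 → −78 °C; aq NaHCO3; then 1 M HCl, THF, rt
Reagents that add atoms: hexamethyldisilazane, C[Si](C)(C)N[Si](C)(C)C; trifluoromethanesulfonic anhydride, O=S(=O)(OS(=O)(=O)C(F)(F)F)C(F)(F)F
Why: O-silylation, bromine–lithium exchange, retro-Brook O-to-C silyl shift and triflation is the standard one-flask entry to ortho-silylaryl triflates; only the oxygen next to lithium can give up its silyl group, so the two hydroxyls of 3 are told apart without selective protection, and dilute acid then removes the remote aryl silyl ether while the C–Si bond, which has no ortho or para donor, stays.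

**Step 3**
Reactants: 8 4-hydroxy-2-methoxy-6-(trimethylsilyl)phenyl trifluoromethanesulfonate
Product: 9 2-methoxy-4-(methoxymethoxy)-6-(trimethylsilyl)phenyl trifluoromethanesulfonate
Conditions: MOMCl, i-Pr2NEt, CH2Cl2, 0 °C → rt
Reagents that add atoms: chloromethyl methyl ether, COCCl
Why: O-alkylation (methoxymethylation) of the only free phenol under amine base, which touches neither the triflate nor the aryl silane, and the resulting acetal tolerates fluoride, unlike a silyl ether.

**Step 4**
Reactants: 9 2-methoxy-4-(methoxymethoxy)-6-(trimethylsilyl)phenyl trifluoromethanesulfonate; 10 dibenzyl malonate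
Product: 13 benzyl 2-[2-(benzyloxy)-2-oxoethyl]-6-methoxy-4-(methoxymethoxy)benzoate, via aryne 11 (not isolated), via benzocyclobutenoxide 12 (not isolated)
Conditions: 10 (1.5 equiv), CsF (3 equiv), MeCN, 70 °C
Reagents that add atoms: none
Why: Fluoride strips the silyl group of 9 and triflate leaves, which frees aryne 11, while CsF also deprotonates malonate 10. The malonate carbanion adds to the aryne carbon remote from OMe (the later C6), so that the aryl anion arises on the carbon beside OMe (the later C1), where the inductive pull of oxygen stabilises it. This anion attacks one ester carbonyl in a 4-exo-trig closure to benzocyclobutenoxide 12, and fragmentation of the strained C–C bond between the two sp3 carbons shifts the benzyloxycarbonyl group onto C1 and releases an arylacetate enolate that is protonated by further 10. The four-membered ring is only transient, so no ring and no stereocentre remain in 13 and nothing stereochemical has to be controlled. The reaction type is the known insertion of arynes into the C–C sigma bond of malonates, the ester counterpart of the acyl-alkylation of 3-alkoxyarynes by beta-keto esters. The only selectivity needed is regiochemical and is secured by the methoxy group next to the triple bond (the OMOM group is too remote to interfere), while the symmetry of 10 makes the choice of carbonyl irrelevant and its excess and higher acidity keep 13 from being arylated again.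

**Step 5**
Reactants: 13 benzyl 2-[2-(benzyloxy)-2-oxoethyl]-6-methoxy-4-(methoxymethoxy)benzoate
Product: 14 benzyl 2-methoxy-6-{2-[methoxy(methyl)amino]-2-oxoethyl}-4-(methoxymethoxy)benzoate
Conditions: MeNH(OMe)·HCl, i-PrMgCl, THF, −20 → 0 °C; cold 1 M HCl
Reagents that add atoms: N,O-dimethylhydroxylamine hydrochloride, CNOC.Cl
Why: Direct ester aminolysis by the magnesium amide of N,O-dimethylhydroxylamine (Weinreb amide synthesis), which reaches the open arylacetic ester while the benzoate, flanked by OMe and the CH2 arm, is shielded on both sides.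

**Step 6**
Reactants: 14 benzyl 2-methoxy-6-{2-[methoxy(methyl)amino]-2-oxoethyl}-4-(methoxymethoxy)benzoate; 15 pentylmagnesium bromide
Product: 17 benzyl 2-methoxy-4-(methoxymethoxy)-6-(2-oxoheptyl)benzoate, via magnesium chelate 16 (not isolated)
Conditions: 15 (2 equiv), THF, −20 → 0 °C; cold 1 M HCl
Reagents that add atoms: none
Why: Weinreb ketone synthesis, in which chelate 16 persists until the quench so that only one pentyl group is delivered, and the low temperature spares the hindered benzoate.

**Step 7**
Reactants: 17 benzyl 2-methoxy-4-(methoxymethoxy)-6-(2-oxoheptyl)benzoate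
Product: 18 benzyl 4-hydroxy-2-methoxy-6-(2-oxoheptyl)benzoate
Conditions: 3 M aq HCl, THF/i-PrOH, 45 °C
Reagents that add atoms: none
Why: Acid hydrolysis of a phenolic MOM acetal, run in a water-rich medium at mild temperature so that the keto ester does not close to a lactone, with benzyl ester and methyl ether inert.

**Step 8**
Reactants: 17 benzyl 2-methoxy-4-(methoxymethoxy)-6-(2-oxoheptyl)benzoate
Product: 20 6,8-dihydroxy-3-pentyl-1H-isochromen-1-one (olivetonide), via olivetonic acid 19 (not isolated)
Conditions: BBr3 (5 equiv), CH2Cl2, −78 °C → rt; H2O; then p-TsOH·H2O (cat.), toluene, 80 °C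
Reagents that add atoms: none
Why: Lewis-acid dealkylation with BBr3 cleaves the methyl ether (helped by chelation to the ortho carbonyl), the MOM acetal and the benzyl ester in one operation, and acid-catalysed enol lactonisation of keto acid 19 gathers the material as the stable isocoumarin.

**Step 9**
Reactants: 20 6,8-dihydroxy-3-pentyl-1H-isochromen-1-one
Product: 21 6,8-bis(benzyloxy)-3-pentyl-1H-isochromen-1-one
Conditions: BnBr (3 equiv), K2CO3, DMF, 60 °C
Reagents that add atoms: benzyl bromide, BrCc1ccccc1
Why: Williamson ether synthesis on both phenols, with warm DMF overcoming the hydrogen bond between the 8-hydroxyl and the lactone carbonyl.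

**Step 10**
Reactants: 21 6,8-bis(benzyloxy)-3-pentyl-1H-isochromen-1-one
Product: 23 2,4-bis(benzyloxy)-6-(2-oxoheptyl)benzoic acid, via potassium carboxylate 22 (not isolated)
Conditions: KOH, EtOH/H2O, 80 °C; then cold 1 M HCl to pH 3, 0 °C
Reagents that add atoms: potassium hydroxide, [K+].[OH-]
Why: Saponification of the enol lactone, where hydroxide opens the isocoumarin at C1 and the released enolate tautomerises to the ketone, and cold acidification with prompt use of 23 should prevent re-closure.

**Step 11**
Reactants: 23 2,4-bis(benzyloxy)-6-(2-oxoheptyl)benzoic acid; 18 benzyl 4-hydroxy-2-methoxy-6-(2-oxoheptyl)benzoate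
Product: 25 benzyl 4-{[2,4-bis(benzyloxy)-6-(2-oxoheptyl)benzoyl]oxy}-2-methoxy-6-(2-oxoheptyl)benzoate, via O-acylisourea 24 (not isolated)
Conditions: DCC, toluene, 0 °C → rt
Reagents that add atoms: none
Why: Carbodiimide esterification as used for depside bonds, between the single free acid and the single free phenol, run without added base so that the benzylic ketone next to the activated carboxyl is not driven to enolise.

**Step 12**
Reactants: 25 benzyl 4-{[2,4-bis(benzyloxy)-6-(2-oxoheptyl)benzoyl]oxy}-2-methoxy-6-(2-oxoheptyl)benzoate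
Product: 26 arthonioic acid
Conditions: H2 (1 atm), 10% Pd/C, EtOAc, rt
Reagents that add atoms: none
Why: Catalytic hydrogenolysis cleaves the two benzyl ethers and the benzyl ester under neutral conditions, which leave the non-conjugated ketones, the depside ester and the methyl ether untouched.

**Compound list**
1 | 5-bromovanillin | O=Cc1cc(Br)c(O)c(OC)c1 | starting material
2 | 3-bromo-4-hydroxy-5-methoxyphenyl formate | O=COc1cc(Br)c(O)c(OC)c1 | intermediate
3 | 2-bromo-6-methoxybenzene-1,4-diol | Oc1cc(Br)c(O)c(OC)c1 | intermediate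
4 | 1-bromo-3-methoxy-2,5-bis(trimethylsilyloxy)benzene | C[Si](C)(C)Oc1cc(Br)c(O[Si](C)(C)C)c(OC)c1 | intermediate
5 | [3-methoxy-2,5-bis(trimethylsilyloxy)phenyl]lithium | [Li]c1cc(O[Si](C)(C)C)cc(OC)c1O[Si](C)(C)C | intermediate
6 | lithium 2-methoxy-6-(trimethylsilyl)-4-(trimethylsilyloxy)phenoxide | [Li+].[O-]c1c(OC)cc(O[Si](C)(C)C)cc1[Si](C)(C)C | intermediate
7 | 2-methoxy-6-(trimethylsilyl)-4-(trimethylsilyloxy)phenyl trifluoromethanesulfonate | COc1cc(O[Si](C)(C)C)cc([Si](C)(C)C)c1OS(=O)(=O)C(F)(F)F | intermediate
8 | 4-hydroxy-2-methoxy-6-(trimethylsilyl)phenyl trifluoromethanesulfonate | COc1cc(O)cc([Si](C)(C)C)c1OS(=O)(=O)C(F)(F)F | intermediate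
9 | 2-methoxy-4-(methoxymethoxy)-6-(trimethylsilyl)phenyl trifluoromethanesulfonate | COCOc1cc(OC)c(OS(=O)(=O)C(F)(F)F)c([Si](C)(C)C)c1 | intermediate
10 | dibenzyl malonate | O=C(CC(=O)OCc1ccccc1)OCc1ccccc1 | starting material
11 | 3-methoxy-5-(methoxymethoxy)benzyne | COCOC1=CC#CC(OC)=C1 | intermediate
12 | cesium 7-(benzyloxy)-8-[(benzyloxy)carbonyl]-5-methoxy-3-(methoxymethoxy)bicyclo[4.2.0]octa-1,3,5-trien-7-olate (transient, configuration undefined) | [Cs+].COCOc1cc(OC)c2c(c1)C(C(=O)OCc1ccccc1)C2([O-])OCc1ccccc1 | intermediate
13 | benzyl 2-[2-(benzyloxy)-2-oxoethyl]-6-methoxy-4-(methoxymethoxy)benzoate | COCOc1cc(OC)c(C(=O)OCc2ccccc2)c(CC(=O)OCc2ccccc2)c1 | intermediate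
14 | benzyl 2-methoxy-6-{2-[methoxy(methyl)amino]-2-oxoethyl}-4-(methoxymethoxy)benzoate | COCOc1cc(OC)c(C(=O)OCc2ccccc2)c(CC(=O)N(C)OC)c1 | intermediate
15 | pentylmagnesium bromide | CCCCC[Mg]Br | starting material
16 | bromomagnesium alkoxide of the tetrahedral adduct of 15 to amide 14 (transient, racemic) | CCCCCC(O[Mg]Br)(Cc1cc(OCOC)cc(OC)c1C(=O)OCc1ccccc1)N(C)OC | intermediate
17 | benzyl 2-methoxy-4-(methoxymethoxy)-6-(2-oxoheptyl)benzoate | CCCCCC(=O)Cc1cc(OCOC)cc(OC)c1C(=O)OCc1ccccc1 | intermediate
18 | benzyl 4-hydroxy-2-methoxy-6-(2-oxoheptyl)benzoate | CCCCCC(=O)Cc1cc(O)cc(OC)c1C(=O)OCc1ccccc1 | intermediate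
19 | 2,4-dihydroxy-6-(2-oxoheptyl)benzoic acid (olivetonic acid) | CCCCCC(=O)Cc1cc(O)cc(O)c1C(=O)O | intermediate
20 | 6,8-dihydroxy-3-pentyl-1H-isochromen-1-one (olivetonide) | CCCCCC1=Cc2cc(O)cc(O)c2C(=O)O1 | intermediate
21 | 6,8-bis(benzyloxy)-3-pentyl-1H-isochromen-1-one | CCCCCC1=Cc2cc(OCc3ccccc3)cc(OCc3ccccc3)c2C(=O)O1 | intermediate
22 | potassium 2,4-bis(benzyloxy)-6-(2-oxoheptyl)benzoate | [K+].CCCCCC(=O)Cc1cc(OCc2ccccc2)cc(OCc2ccccc2)c1C(=O)[O-] | intermediate
23 | 2,4-bis(benzyloxy)-6-(2-oxoheptyl)benzoic acid | CCCCCC(=O)Cc1cc(OCc2ccccc2)cc(OCc2ccccc2)c1C(=O)O | intermediate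
24 | O-[2,4-bis(benzyloxy)-6-(2-oxoheptyl)benzoyl]-N,N'-dicyclohexylisourea | CCCCCC(=O)Cc1cc(OCc2ccccc2)cc(OCc2ccccc2)c1C(=O)OC(=NC1CCCCC1)NC1CCCCC1 | intermediate
25 | benzyl 4-{[2,4-bis(benzyloxy)-6-(2-oxoheptyl)benzoyl]oxy}-2-methoxy-6-(2-oxoheptyl)benzoate | CCCCCC(=O)Cc1cc(OCc2ccccc2)cc(OCc2ccccc2)c1C(=O)Oc1cc(CC(=O)CCCCC)c(C(=O)OCc2ccccc2)c(OC)c1 | intermediate
26 | arthonioic acid, 4-{[2,4-dihydroxy-6-(2-oxoheptyl)benzoyl]oxy}-2-methoxy-6-(2-oxoheptyl)benzoic acid | CCCCCC(=O)Cc1cc(O)cc(O)c1C(=O)Oc1cc(CC(=O)CCCCC)c(C(=O)O)c(OC)c1 | target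

**Step count**
Total step count: 12.
Longest linear sequence: 11 (steps 1–6, then 8–12). Step 7 is the one-step side branch from 17.

**Steps most likely to fail**

**Step 11.**
- What may go wrong: after activation, the carboxyl carbon may be captured from within by the enol oxygen of the neighbouring ketone, which is enol lactonisation. The O-acylisourea may also undergo an O-to-N acyl shift. Either process could be faster than attack of the phenol on the doubly ortho-substituted acyl group.
- Fallback: it masks the ketone before the coupling. It sets out from 23 and comes back at 25.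
- The carboxylate of 23 is alkylated with allyl bromide and KHCO3 in DMF to allyl 2,4-bis(benzyloxy)-6-(2-oxoheptyl)benzoate F1.
- Ketalisation with 1,2-bis(trimethylsilyloxy)ethane and catalytic TMSOTf in CH2Cl2 at low temperature gives allyl 2,4-bis(benzyloxy)-6-[(2-pentyl-1,3-dioxolan-2-yl)methyl]benzoate F2.
- Pd(PPh3)4 with morpholine in THF then frees 2,4-bis(benzyloxy)-6-[(2-pentyl-1,3-dioxolan-2-yl)methyl]benzoic acid F3.
- F3 can no longer enolise, so it can be coupled with 18 under DCC and catalytic DMAP. This gives benzyl 4-({2,4-bis(benzyloxy)-6-[(2-pentyl-1,3-dioxolan-2-yl)methyl]benzoyl}oxy)-2-methoxy-6-(2-oxoheptyl)benzoate F4.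
- PPTS in wet acetone at 40 °C removes the dioxolane and returns 25.

**Step 4.**
- What may go wrong: proton transfer from the CH-acidic malonate to the aryl anion may outrun the 4-exo-trig acyl capture, which leads to plain alpha-arylation. Repeated arylation may also consume the aryne.
- Fallback: it releases the same aryne by ortho-deprotonation of a bromoarene, in a medium that holds the malonate only as its enolate. The aryl anion then meets no proton donor and acyl capture is its only exit. This fallback sets out from 10 and comes back at 13.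
- Commercial 4-bromo-3-methoxyphenol F5 is converted with MOMCl and i-Pr2NEt into 1-bromo-2-methoxy-4-(methoxymethoxy)benzene F6.
- Malonate 10 (2 equiv) is turned by LiTMP in THF at −78 °C into lithium dibenzyl malonate enolate F7.
- Further LiTMP then removes the only hydrogen ortho to bromine in F6. Loss of bromide gives 11, which inserts as in step 4 while the mixture warms to rt.

**Step 2.**
- What may go wrong: butyllithium may attack silicon of the remote silyl ether, or the silyl migration may stay incomplete. Either would lead to double triflation or to simple loss of bromine.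
- Fallback: it differentiates the two hydroxyls before the metalation. It sets out from 3 and comes back at 9, which makes step 3 unnecessary.
- One equivalent of MOMCl with i-Pr2NEt in CH2Cl2 at −20 °C should alkylate the unflanked hydroxyl on steric grounds. This gives 2-bromo-6-methoxy-4-(methoxymethoxy)phenol F8, and the regioisomer is removed by chromatography.
- HMDS gives [2-bromo-6-methoxy-4-(methoxymethoxy)phenoxy]trimethylsilane F9.
- n-BuLi brings about exchange and retro-Brook shift to lithium 2-methoxy-4-(methoxymethoxy)-6-(trimethylsilyl)phenoxide F10, and Tf2O converts F10 into 9.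

**Further compounds**
F1 | step 11 | allyl 2,4-bis(benzyloxy)-6-(2-oxoheptyl)benzoate | CCCCCC(=O)Cc1cc(OCc2ccccc2)cc(OCc2ccccc2)c1C(=O)OCC=C
F2 | step 11 | allyl 2,4-bis(benzyloxy)-6-[(2-pentyl-1,3-dioxolan-2-yl)methyl]benzoate | CCCCCC1(Cc2cc(OCc3ccccc3)cc(OCc3ccccc3)c2C(=O)OCC=C)OCCO1
F3 | step 11 | 2,4-bis(benzyloxy)-6-[(2-pentyl-1,3-dioxolan-2-yl)methyl]benzoic acid | CCCCCC1(Cc2cc(OCc3ccccc3)cc(OCc3ccccc3)c2C(=O)O)OCCO1
F4 | step 11 | benzyl 4-({2,4-bis(benzyloxy)-6-[(2-pentyl-1,3-dioxolan-2-yl)methyl]benzoyl}oxy)-2-methoxy-6-(2-oxoheptyl)benzoate | CCCCCC1(Cc2cc(OCc3ccccc3)cc(OCc3ccccc3)c2C(=O)Oc2cc(CC(=O)CCCCC)c(C(=O)OCc3ccccc3)c(OC)c2)OCCO1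
F5 | step 4 | 4-bromo-3-methoxyphenol (purchased) | COc1cc(O)ccc1Br
F6 | step 4 | 1-bromo-2-methoxy-4-(methoxymethoxy)benzene | COCOc1ccc(Br)c(OC)c1
F7 | step 4 | lithium dibenzyl malonate enolate | [Li+].O=C(OCc1ccccc1)[CH-]C(=O)OCc1ccccc1
F8 | step 2 | 2-bromo-6-methoxy-4-(methoxymethoxy)phenol | COCOc1cc(Br)c(O)c(OC)c1
F9 | step 2 | [2-bromo-6-methoxy-4-(methoxymethoxy)phenoxy]trimethylsilane | COCOc1cc(Br)c(O[Si](C)(C)C)c(OC)c1
F10 | step 2 | lithium 2-methoxy-4-(methoxymethoxy)-6-(trimethylsilyl)phenoxide | [Li+].[O-]c1c(OC)cc(OCOC)cc1[Si](C)(C)C
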